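**Plan**
- Retrosynthesis: the C3–O ester bond is cut first (trienoic acid from (E)-non-3-en-2-one), then C7=C11 (acetone aldol and dehydration on the C8 ketone), then C5–C10 and C8–C9 together, which opens rings A and B to an acyclic 1,7,9-decatriene. The chain is then cut at C7=C8 (Wittig), C5=C6 (Horner–Wadsworth–Emmons) and C3–C4 (aldol).
- Enabling feature: ring B holds the quaternary C5, the fusion CH C10 and the vicinal oxygens on C8 and C9. C5–C8 can therefore be a 1-benzyloxydiene and C9=C10 an (E)-alkenylboronate whose boron becomes the C9 hydroxyl, with C1–C4 of ring A as the four-carbon tether.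
- Forward: the chain C9≡C10–C1–C2–C3–C4–C5(=C6–C7=C8–OBn) is built, boron is placed on C9, one Diels–Alder step closes rings A and B together, ring B is adjusted (C9–OH, C8=O, C7 isopropylidene), and the side chain is attached last.
- Stereochemistry: C3 and C4 come from an Evans syn-aldol. C5, C10 and C9 (and the transient C8) come from the cycloaddition, through the two (E)-alkenes and the equatorial C3/C4 substituents of the tether; the C–B bond is oxidised with retention.

Key step: step 12

Remark: locants are those of eremophilane (ring A = C1–C5 + C10, ring B = C5–C10); α/β refer to the usual drawing with the C5 methyl β. The O8 group is benzyl so that one hydrogenation both saturates C6=C7 and frees O8.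

**Step 1**
Reactants: 1 pent-4-yn-1-ol
Product: 2 pent-4-ynal
Conditions: Dess–Martin periodinane, CH2Cl2, 0 °C → rt; used as a CH2Cl2 solution
Reagents that add atoms: none
Why: Dess–Martin oxidation takes a primary alcohol to the aldehyde without over-oxidation and leaves the terminal alkyne untouched.

**Step 2**
Reactants: 2 pent-4-ynal; 3 (S)-4-benzyl-3-propanoyl-1,3-oxazolidin-2-one
Product: 5 (4S)-4-benzyl-3-[(2S,3R)-3-hydroxy-2-methylhept-6-ynoyl]-1,3-oxazolidin-2-one, via boron (Z)-enolate 4 (not isolated)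
Conditions: n-Bu2BOTf, i-Pr2NEt, CH2Cl2, –78 → 0 °C; then 2, –78 → 0 °C; pH 7 buffer, MeOH, 30% H2O2, 0 °C
Reagents that add atoms: none
Why: Evans syn-aldol reaction in which the (Z)-boron enolate reacts through a chair Zimmerman–Traxler transition state on the face opposite the auxiliary benzyl group, which sets C4 (S in the adduct) and C3 (R) in the syn relationship of the target.

**Step 3**
Reactants: 5 aldol adduct
Product: 6 (2S,3R)-3-hydroxy-N-methoxy-N,2-dimethylhept-6-ynamide
Conditions: MeONHMe·HCl, AlMe3, CH2Cl2, –20 → 0 °C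
Reagents that add atoms: N,O-dimethylhydroxylamine hydrochloride, CNOC.Cl
Why: Weinreb transamidation by the aluminium amide is directed to the exocyclic carbonyl by the free β-hydroxyl (as its aluminium alkoxide) and releases the auxiliary without touching C3 or C4.

**Step 4**
Reactants: 6 hydroxy Weinreb amide
Product: 7 (2S,3R)-3-[(tert-butyldimethylsilyl)oxy]-N-methoxy-N,2-dimethylhept-6-ynamide
Conditions: TBSOTf, 2,6-lutidine, CH2Cl2, –78 → 0 °C
Reagents that add atoms: tert-butyldimethylsilyl trifluoromethanesulfonate, CC(C)(C)[Si](C)(C)OS(=O)(=O)C(F)(F)F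
Why: Silylation of a secondary alcohol with a silyl triflate and a hindered base is fast at low temperature and avoids retro-aldol cleavage.

**Step 5**
Reactants: 7 silyl ether Weinreb amide
Product: 8 (3S,4R)-4-[(tert-butyldimethylsilyl)oxy]-3-methyloct-7-yn-2-one
Conditions: MeMgBr (excess), THF, 0 °C; aq. NH4Cl
Reagents that add atoms: methylmagnesium bromide, C[Mg]Br
Why: Weinreb ketone synthesis in which the chelated tetrahedral intermediate survives until work-up, so neither over-addition nor epimerisation at the α-carbon is expected; the methyl delivered here becomes the C5 methyl.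

**Step 6**
Reactants: 8 methyl ketone
Product: 9 ethyl (2E,4R,5R)-5-[(tert-butyldimethylsilyl)oxy]-3,4-dimethylnon-2-en-8-ynoate
Conditions: (EtO)2P(O)CH2CO2Et, NaH, THF, 0 → 50 °C
Reagents that add atoms: triethyl phosphonoacetate, CCOC(=O)CP(=O)(OCC)OCC
Why: Horner–Wadsworth–Emmons olefination of a methyl ketone places the ester trans to the larger α-branched substituent, which gives the (E)-C5=C6 bond with the methyl in the position that is later inside the diene, and the weakly basic phosphonate anion should leave the α-stereocentre intact.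

**Step 7**
Reactants: 9 enoate
Product: 10 (2E,4R,5R)-5-[(tert-butyldimethylsilyl)oxy]-3,4-dimethylnon-2-en-8-yn-1-ol
Conditions: i-Bu2AlH, CH2Cl2, –78 °C; aq. potassium sodium tartrate
Reagents that add atoms: none
Why: 1,2-Reduction of an α,β-unsaturated ester by i-Bu2AlH gives the allylic alcohol without affecting the alkyne, the silyl ether or the alkene geometry.

**Step 8**
Reactants: 10 allylic alcohol
Product: 11 (2E,4R,5R)-5-[(tert-butyldimethylsilyl)oxy]-3,4-dimethylnon-2-en-8-ynal
Conditions: MnO2, CH2Cl2, rt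
Reagents that add atoms: none
Why: Allylic oxidation with MnO2 is selective for the allylic alcohol and does not isomerise the trisubstituted alkene.

**Step 9**
Reactants: 12 benzyl chloromethyl ether; 13 triphenylphosphine
Product: 14 [(benzyloxy)methyl]triphenylphosphonium chloride
Conditions: PhMe, 50 °C
Reagents that add atoms: none
Why: SN2 quaternisation of the phosphine by the activated α-chloro ether gives the crystalline phosphonium salt.

**Step 10**
Reactants: 11 enal; 14 phosphonium chloride
Product: 16 tert-butyl{[(1E,3E,5R,6R)-1-(benzyloxy)-4,5-dimethyldeca-1,3-dien-9-yn-6-yl]oxy}dimethylsilane, via ylide 15 (not isolated)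
Conditions: 14, NaN(SiMe3)2, THF, –78 → 0 °C; then 11, –78 °C → rt; Et3N-deactivated silica
Reagents that add atoms: none
Why: Wittig olefination of an enal with a non-stabilised alkoxymethylene ylide installs C8 and O8 as the dienyl ether; an E/Z mixture at C7=C8 must be expected, from which the (1E,3E)-isomer, the only one able to reach the s-cis diene, is carried forward.

**Step 11**
Reactants: 16 dienyl ether alkyne; 17 pinacolborane
Product: 18 2-[(1E,5R,6R,7E,9E)-10-(benzyloxy)-5-[(tert-butyldimethylsilyl)oxy]-6,7-dimethyldeca-1,7,9-trien-1-yl]-4,4,5,5-tetramethyl-1,3,2-dioxaborolane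
Conditions: 17, Cp2Zr(H)Cl (10 mol %), Et3N (10 mol %), CH2Cl2, rt
Reagents that add atoms: none
Why: Zirconium-catalysed hydroboration adds Zr–H syn and anti-Markovnikov to the terminal alkyne and exchanges with pinacolborane to give the (E)-alkenylboronate, while the trisubstituted alkene and the enol ether are not hydrozirconated.

**Step 12**
Reactants: 18 triene boronate
Product: 19 trans-fused cycloadduct 8α-(benzyloxy)-3α-(tert-butyldimethylsilyloxy)-4β,5β-dimethyl-9α-(pinacolatoboryl)-10αH-Δ6-octalin
Conditions: PhMe (0.005 M), 2,6-di-tert-butyl-4-methylphenol (0.1 equiv), 170 °C, sealed base-washed tube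
Reagents that add atoms: none
Why: Concerted suprafacial [4+2] cycloaddition in which the HOMO of the 1-benzyloxy-4,4-dialkyl diene C5=C6–C7=C8 meets the LUMO of the (E)-alkenylboronate C9=C10, lowered by the vacant boron p orbital; the closest known reaction types are the thermal intramolecular Diels–Alder reaction of 1,7,9-decatrienes and the Diels–Alder reaction of alkenylboronic esters. Ring B is the new cyclohexene made by the σ-bonds C5–C10 and C8–C9, and ring A closes at the same moment as a six-membered carbocycle because C5–C10 joins the two ends of the four-carbon tether C1–C4 (fused mode, tether on the diene terminus). C9 is fixed relative to C10 by the (E)-geometry of the boronate (boron cis to H10), C8 by the (E)-enol ether together with the boronate-endo orientation (O8 cis to boron), and the trans relation of the C5 methyl to H10 by the same boronate-endo, tether-exo arrangement. The absolute sense at C5 and C10 is relayed from C3 and C4, since the tether folds as a chair with the silyloxy and methyl groups equatorial, whereas attack on the other diene face would place the C3 silyloxy group 1,3-diaxial to the methyl on C5. The step needs endo over exo selectivity and a cycloaddition faster than the [1,5]-hydrogen shift of the inside methyl; the unsubstituted C6 and C7 leave room for the endo boronate, O8 raises the diene HOMO, and high dilution with a radical inhibitor suppresses intermolecular paths.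

**Step 13**
Reactants: 19 cycloadduct
Product: 20 8α-(benzyloxy)-3α-(tert-butyldimethylsilyloxy)-4β,5β-dimethyl-10αH-Δ6-octalin-9α-ol
Conditions: 30% H2O2, NaOH (aq), THF, 0 °C
Reagents that add atoms: hydrogen peroxide, OO
Why: Alkaline peroxide oxidation of the C–B bond proceeds by 1,2-migration of carbon from boron to oxygen with retention, so the equatorial 9α-boronate becomes the 9α-alcohol, and at 0 °C it should outpace β-alkoxy elimination.

**Step 14**
Reactants: 20 alcohol
Product: 21 8α-(benzyloxy)-3α-(tert-butyldimethylsilyloxy)-4β,5β-dimethyl-9α-(triisopropylsilyloxy)-10αH-Δ6-octalin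
Conditions: TIPSOTf, 2,6-lutidine, CH2Cl2, 0 °C → rt
Reagents that add atoms: triisopropylsilyl trifluoromethanesulfonate, CC(C)[Si](C(C)C)(C(C)C)OS(=O)(=O)C(F)(F)F
Why: Silyl triflate silylation protects the hindered equatorial C9 hydroxyl with a group that later outlasts the C3 silyl ether and shields H9 from base.

**Step 15**
Reactants: 21 bis-silyl benzyl ether
Product: 22 3α-(tert-butyldimethylsilyloxy)-4β,5β-dimethyl-9α-(triisopropylsilyloxy)-10αH-decalin-8α-ol
Conditions: H2 (1 atm), Pd/C, EtOAc, rt
Reagents that add atoms: none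
Why: Heterogeneous hydrogenation saturates the cis-disubstituted C6=C7 bond and hydrogenolyses the benzyl ether in one operation, the alkene being expected to be reduced before C–O cleavage so that the C8–O bond is no longer allylic when the benzyl group leaves.

**Step 16**
Reactants: 22 alcohol
Product: 23 3α-(tert-butyldimethylsilyloxy)-4β,5β-dimethyl-9α-(triisopropylsilyloxy)-10αH-decalin-8-one
Conditions: Dess–Martin periodinane, NaHCO3, CH2Cl2, rt
Reagents that add atoms: none
Why: Dess–Martin oxidation of the secondary alcohol under buffered, non-enolising conditions gives the C8 ketone without epimerising the α-silyloxy centre C9.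

**Step 17**
Reactants: 23 ketone
Product: 26 7-(2-hydroxypropan-2-yl) derivative of ketone 23 (C7 epimers), via lithium enolate 24 (not isolated), via chlorozinc enolate 25 (not isolated)
Conditions: LiN(i-Pr)2, THF, –78 °C; ZnCl2, –78 °C; acetone, –78 → –40 °C; aq. NH4Cl
Reagents that add atoms: acetone, CC(C)=O
Why: Directed aldol addition in which the amide base removes the less hindered C7 proton (H9 is tertiary and flanked by the silyloxy group) and the zinc aldolate resists retro-aldol and proton transfer; the new C7 centre is of no consequence because it becomes sp2 in the next step.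

**Step 18**
Reactants: 26 β-hydroxy ketone
Product: 28 3α-(tert-butyldimethylsilyloxy)-9α-(triisopropylsilyloxy)-10αH-eremophil-7(11)-en-8-one, via tertiary mesylate 27 (not isolated)
Conditions: MsCl, Et3N, CH2Cl2, 0 °C; then DBU, rt
Reagents that add atoms: none
Why: Sulfonylation of the tertiary alcohol through sulfene followed by E1cB elimination, with base equilibration of any isopropenyl isomer, gives the conjugated isopropylidene ketone.

**Step 19**
Reactants: 28 enone
Product: 29 3α-hydroxy-9α-(triisopropylsilyloxy)-10αH-eremophil-7(11)-en-8-one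
Conditions: camphor-10-sulfonic acid (cat.), MeOH/CH2Cl2, 0 °C → rt
Reagents that add atoms: none
Why: Acid-catalysed methanolysis removes the tert-butyldimethylsilyl ether, whereas the triisopropylsilyl ether is bulkier and its oxygen is deactivated towards protonation by the adjacent carbonyl.

**Step 20**
Reactants: 30 (E)-non-3-en-2-one
Product: 31 ethyl (2E,4E,6E)-5-methyldodeca-2,4,6-trienoate
Conditions: (EtO)2P(O)CH2CH=CHCO2Et, LiN(SiMe3)2, THF, –78 → 0 °C
Reagents that add atoms: triethyl 4-phosphonocrotonate, CCOC(=O)/C=C/CP(=O)(OCC)OCC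
Why: Vinylogous Horner–Wadsworth–Emmons olefination adds four carbons to the ketone and should favour the (4E)-alkene, with the alkenyl group trans to the chain; any (4Z)-isomer is removed by chromatography here or by crystallisation of the acid.

**Step 21**
Reactants: 31 trienoate
Product: 32 (2E,4E,6E)-5-methyldodeca-2,4,6-trienoic acid
Conditions: LiOH, THF/MeOH/H2O, rt; then aq. HCl
Reagents that add atoms: lithium hydroxide, [Li+].[OH-]
Why: Saponification of the ethyl ester under mild conditions leaves the all-(E) triene unchanged.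

**Step 22**
Reactants: 29 C3 alcohol; 32 trienoic acid
Product: 34 9α-(triisopropylsilyloxy)-8-oxo-10αH-eremophil-7(11)-en-3α-yl (2E,4E,6E)-5-methyldodeca-2,4,6-trienoate, via mixed anhydride 33 (not isolated)
Conditions: 32, 2,4,6-Cl3C6H2COCl, Et3N, THF, rt; then 29, DMAP, PhMe, rt
Reagents that add atoms: none
Why: Yamaguchi esterification, in which DMAP attacks the unhindered acyl carbon of the mixed anhydride, acylates the hindered secondary C3 hydroxyl with retention at C3.

**Step 23**
Reactants: 34 silyl-protected ester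
Product: 35 (3R,4R,5R,9S,10R)-9-hydroxy-8-oxoeremophil-7(11)-en-3-yl (2E,4E,6E)-5-methyldodeca-2,4,6-trienoate (CNP0211657.1)
Conditions: n-Bu4NF, AcOH, THF, 0 °C → rt
Reagents that add atoms: none
Why: Buffered fluoride desilylation is accelerated at the α-keto silyl ether and, with acetic acid present, should spare the trienoate, the cross-conjugated enone and the equatorial C9 configuration.

**Compound list**
1 | pent-4-yn-1-ol | C#CCCCO | starting material
2 | pent-4-ynal | C#CCCC=O | intermediate
3 | (S)-4-benzyl-3-propanoyl-1,3-oxazolidin-2-one | CCC(=O)N1[C@@H](Cc2ccccc2)COC1=O | starting material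
4 | di-n-butylboron (Z)-enolate of 3 | C/C=C(\OB(CCCC)CCCC)N1[C@@H](Cc2ccccc2)COC1=O | intermediate (not isolated)
5 | (4S)-4-benzyl-3-[(2S,3R)-3-hydroxy-2-methylhept-6-ynoyl]-1,3-oxazolidin-2-one | O=C([C@@H](C)[C@H](O)CCC#C)N1[C@@H](Cc2ccccc2)COC1=O | intermediate
6 | (2S,3R)-3-hydroxy-N-methoxy-N,2-dimethylhept-6-ynamide | CON(C)C(=O)[C@@H](C)[C@H](O)CCC#C | intermediate
7 | (2S,3R)-3-[(tert-butyldimethylsilyl)oxy]-N-methoxy-N,2-dimethylhept-6-ynamide | CON(C)C(=O)[C@@H](C)[C@H](O[Si](C)(C)C(C)(C)C)CCC#C | intermediate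
8 | (3S,4R)-4-[(tert-butyldimethylsilyl)oxy]-3-methyloct-7-yn-2-one | CC(=O)[C@@H](C)[C@H](O[Si](C)(C)C(C)(C)C)CCC#C | intermediate
9 | ethyl (2E,4R,5R)-5-[(tert-butyldimethylsilyl)oxy]-3,4-dimethylnon-2-en-8-ynoate | CCOC(=O)/C=C(\C)[C@@H](C)[C@H](O[Si](C)(C)C(C)(C)C)CCC#C | intermediate
10 | (2E,4R,5R)-5-[(tert-butyldimethylsilyl)oxy]-3,4-dimethylnon-2-en-8-yn-1-ol | OC/C=C(\C)[C@@H](C)[C@H](O[Si](C)(C)C(C)(C)C)CCC#C | intermediate
11 | (2E,4R,5R)-5-[(tert-butyldimethylsilyl)oxy]-3,4-dimethylnon-2-en-8-ynal | O=C/C=C(\C)[C@@H](C)[C@H](O[Si](C)(C)C(C)(C)C)CCC#C | intermediate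
12 | benzyl chloromethyl ether | ClCOCc1ccccc1 | starting material
13 | triphenylphosphine | c1ccc(cc1)P(c1ccccc1)c1ccccc1 | starting material
14 | [(benzyloxy)methyl]triphenylphosphonium chloride | [Cl-].c1ccccc1COC[P+](c1ccccc1)(c1ccccc1)c1ccccc1 | intermediate
15 | (benzyloxymethylene)triphenylphosphorane | c1ccccc1COC=P(c1ccccc1)(c1ccccc1)c1ccccc1 | intermediate (not isolated)
16 | tert-butyl{[(1E,3E,5R,6R)-1-(benzyloxy)-4,5-dimethyldeca-1,3-dien-9-yn-6-yl]oxy}dimethylsilane | c1ccccc1CO/C=C/C=C(C)/[C@@H](C)[C@H](O[Si](C)(C)C(C)(C)C)CCC#C | intermediate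
17 | pinacolborane | CC1(C)OBOC1(C)C | starting material
18 | 2-[(1E,5R,6R,7E,9E)-10-(benzyloxy)-5-[(tert-butyldimethylsilyl)oxy]-6,7-dimethyldeca-1,7,9-trien-1-yl]-4,4,5,5-tetramethyl-1,3,2-dioxaborolane | c1ccccc1CO/C=C/C=C(C)/[C@@H](C)[C@H](O[Si](C)(C)C(C)(C)C)CC/C=C/B1OC(C)(C)C(C)(C)O1 | intermediate
19 | trans-fused cycloadduct: 8α-benzyloxy, 3α-tert-butyldimethylsilyloxy, 4β,5β-dimethyl, 9α-pinacolatoboryl, 10α-H, C6=C7 | CC(C)(C)[Si](C)(C)O[C@@H]1CC[C@H]2[C@H](B3OC(C)(C)C(C)(C)O3)[C@H](OCc3ccccc3)C=C[C@]2(C)[C@H]1C | intermediate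
20 | 9α-alcohol corresponding to 19 | CC(C)(C)[Si](C)(C)O[C@@H]1CC[C@H]2[C@H](O)[C@H](OCc3ccccc3)C=C[C@]2(C)[C@H]1C | intermediate
21 | 9α-triisopropylsilyl ether of 20 | CC(C)(C)[Si](C)(C)O[C@@H]1CC[C@H]2[C@H](O[Si](C(C)C)(C(C)C)C(C)C)[C@H](OCc3ccccc3)C=C[C@]2(C)[C@H]1C | intermediate
22 | 3α-(tert-butyldimethylsilyloxy)-4β,5β-dimethyl-9α-(triisopropylsilyloxy)-10αH-decalin-8α-ol | CC(C)(C)[Si](C)(C)O[C@@H]1CC[C@H]2[C@H](O[Si](C(C)C)(C(C)C)C(C)C)[C@H](O)CC[C@]2(C)[C@H]1C | intermediate
23 | 3α-(tert-butyldimethylsilyloxy)-4β,5β-dimethyl-9α-(triisopropylsilyloxy)-10αH-decalin-8-one | CC(C)(C)[Si](C)(C)O[C@@H]1CC[C@H]2[C@H](O[Si](C(C)C)(C(C)C)C(C)C)C(=O)CC[C@]2(C)[C@H]1C | intermediate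
24 | lithium C7=C8 enolate of 23 | CC(C)(C)[Si](C)(C)O[C@@H]1CC[C@H]2[C@H](O[Si](C(C)C)(C(C)C)C(C)C)C(O[Li])=CC[C@]2(C)[C@H]1C | intermediate (not isolated)
25 | chlorozinc C7=C8 enolate of 23 | CC(C)(C)[Si](C)(C)O[C@@H]1CC[C@H]2[C@H](O[Si](C(C)C)(C(C)C)C(C)C)C(O[Zn]Cl)=CC[C@]2(C)[C@H]1C | intermediate (not isolated)
26 | 7-(2-hydroxypropan-2-yl) derivative of 23 (C7 epimers) | CC(C)(C)[Si](C)(C)O[C@@H]1CC[C@H]2[C@H](O[Si](C(C)C)(C(C)C)C(C)C)C(=O)C(C(C)(C)O)C[C@]2(C)[C@H]1C | intermediate
27 | tertiary methanesulfonate of 26 | CC(C)(C)[Si](C)(C)O[C@@H]1CC[C@H]2[C@H](O[Si](C(C)C)(C(C)C)C(C)C)C(=O)C(C(C)(C)OS(C)(=O)=O)C[C@]2(C)[C@H]1C | intermediate (not isolated)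
28 | 3α-(tert-butyldimethylsilyloxy)-9α-(triisopropylsilyloxy)-10αH-eremophil-7(11)-en-8-one | CC(C)(C)[Si](C)(C)O[C@@H]1CC[C@H]2[C@H](O[Si](C(C)C)(C(C)C)C(C)C)C(=O)C(=C(C)C)C[C@]2(C)[C@H]1C | intermediate
29 | 3α-hydroxy-9α-(triisopropylsilyloxy)-10αH-eremophil-7(11)-en-8-one | O[C@@H]1CC[C@H]2[C@H](O[Si](C(C)C)(C(C)C)C(C)C)C(=O)C(=C(C)C)C[C@]2(C)[C@H]1C | intermediate
30 | (E)-non-3-en-2-one | CCCCC/C=C/C(C)=O | starting material
31 | ethyl (2E,4E,6E)-5-methyldodeca-2,4,6-trienoate | CCCCC/C=C/C(C)=C/C=C/C(=O)OCC | intermediate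
32 | (2E,4E,6E)-5-methyldodeca-2,4,6-trienoic acid | CCCCC/C=C/C(C)=C/C=C/C(=O)O | intermediate
33 | (2E,4E,6E)-5-methyldodeca-2,4,6-trienoic 2,4,6-trichlorobenzoic anhydride | CCCCC/C=C/C(C)=C/C=C/C(=O)OC(=O)c1c(Cl)cc(Cl)cc1Cl | intermediate (not isolated)
34 | 9α-(triisopropylsilyloxy)-8-oxo-10αH-eremophil-7(11)-en-3α-yl (2E,4E,6E)-5-methyldodeca-2,4,6-trienoate | CCCCC/C=C/C(C)=C/C=C/C(=O)O[C@@H]1CC[C@H]2[C@H](O[Si](C(C)C)(C(C)C)C(C)C)C(=O)C(=C(C)C)C[C@]2(C)[C@H]1C | intermediate
35 | (3R,4R,5R,9S,10R)-9-hydroxy-8-oxoeremophil-7(11)-en-3-yl (2E,4E,6E)-5-methyldodeca-2,4,6-trienoate (CNP0211657.1) | CCCCC/C=C/C(C)=C/C=C/C(=O)O[C@@H]1CC[C@H]2[C@H](O)C(=O)C(=C(C)C)C[C@]2(C)[C@H]1C | target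

**Step count**
Total: 23 steps. Longest linear sequence: 20 steps (1 → 35 through steps 1–8, 10–19, 22 and 23).

**Steps most likely to fail**

1. Step 12. The cycloaddition may be too slow at a temperature where the inside C5 methyl undergoes a [1,5]-hydrogen shift into the dienyl ether, and the weakly activating boronate may not discriminate well between the endo (trans-fused) and exo (cis-fused) transition states. The fallback changes the activating group on C9 to acetyl and brings in O9 by Baeyer–Villiger oxidation. It sets out from alkyne 16: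
   - Deprotonation with n-BuLi (THF, –78 °C) and addition to acetaldehyde should give the propargylic alcohol F1.
   - Trans-hydroalumination with NaAlH2(OCH2CH2OMe)2 (THF, 0 °C) should give the (E)-allylic alcohol F2.
   - MnO2 should give the (E)-enone F3, which should cyclise in toluene at 60–80 °C through the same C5–C10/C8–C9 bond formation to the 9α-acetyl trans-fused adduct F4.
   - H2 over Pd/C should saturate C6=C7 and remove the benzyl group to give the hydroxy ketone F5.
   - m-CPBA/NaHCO3 should insert oxygen with retention at C9 to give the 9α-acetate F6, and Dess–Martin periodinane should give the keto acetate F7.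
   - K2CO3 in MeOH at 0 °C should free the α-ketol F8, and TIPSOTf/2,6-lutidine returns the material to the route at 23.

2. Step 10. The alkoxymethylene ylide may give poor E/Z selectivity at C7=C8, and the (1Z)-dienyl ether cannot reach the reactive s-cis conformation. The fallback makes the same bond by a Horner–Wittig sequence with separable adducts and a stereospecific elimination. It sets out from enal 11:
   - Arbuzov reaction of 12 with ethyl diphenylphosphinite should give [(benzyloxy)methyl]diphenylphosphine oxide F9.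
   - Lithiation of this reagent (LiN(i-Pr)2, THF, –78 °C) and addition to 11 should give the diastereomeric β-hydroxy phosphine oxides F10, which are separated on silica.
   - The threo adduct undergoes syn-elimination with KH in THF and should give 16 as the single (1E)-isomer, where the route is rejoined.

3. Step 17. Proton transfer from acetone to the enolate and retro-aldol cleavage may limit conversion. The fallback replaces the metal enolate by a silyl enol ether and a Lewis-acid-driven addition. It sets out from ketone 23: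
   - LiN(i-Pr)2 and Me3SiCl (THF, –78 °C) should give the C7=C8 trimethylsilyl enol ether F11.
   - A Mukaiyama aldol addition to acetone with TiCl4 (CH2Cl2, –78 °C) should give 26, where the route is rejoined.

**Further compounds**
F1 | step 12 | (5E,7E,9R,10R)-5,7-dien-3-yn-2-ol precursor: 11-(benzyloxy)-6-(tert-butyldimethylsilyloxy)-7,8-dimethylundeca-8,10-dien-3-yn-2-ol (carbinol epimers) | c1ccccc1CO/C=C/C=C(C)/[C@@H](C)[C@H](O[Si](C)(C)C(C)(C)C)CCC#CC(C)O
F2 | step 12 | (3E,8E,10E)-11-(benzyloxy)-6-(tert-butyldimethylsilyloxy)-7,8-dimethylundeca-3,8,10-trien-2-ol (carbinol epimers) | c1ccccc1CO/C=C/C=C(C)/[C@@H](C)[C@H](O[Si](C)(C)C(C)(C)C)CC/C=C/C(C)O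
F3 | step 12 | (3E,6R,7R,8E,10E)-11-(benzyloxy)-6-(tert-butyldimethylsilyloxy)-7,8-dimethylundeca-3,8,10-trien-2-one | c1ccccc1CO/C=C/C=C(C)/[C@@H](C)[C@H](O[Si](C)(C)C(C)(C)C)CC/C=C/C(C)=O
F4 | step 12 | trans-fused 9α-acetyl cycloadduct (8α-benzyloxy, 3α-tert-butyldimethylsilyloxy, 4β,5β-dimethyl, 10α-H, C6=C7) | CC(C)(C)[Si](C)(C)O[C@@H]1CC[C@H]2[C@H](C(C)=O)[C@H](OCc3ccccc3)C=C[C@]2(C)[C@H]1C
F5 | step 12 | saturated 9α-acetyl-8α-hydroxy decalin | CC(C)(C)[Si](C)(C)O[C@@H]1CC[C@H]2[C@H](C(C)=O)[C@H](O)CC[C@]2(C)[C@H]1C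
F6 | step 12 | 9α-acetoxy-8α-hydroxy decalin | CC(C)(C)[Si](C)(C)O[C@@H]1CC[C@H]2[C@H](OC(C)=O)[C@H](O)CC[C@]2(C)[C@H]1C
F7 | step 12 | 9α-acetoxy decalin-8-one | CC(C)(C)[Si](C)(C)O[C@@H]1CC[C@H]2[C@H](OC(C)=O)C(=O)CC[C@]2(C)[C@H]1C
F8 | step 12 | 9α-hydroxy decalin-8-one | CC(C)(C)[Si](C)(C)O[C@@H]1CC[C@H]2[C@H](O)C(=O)CC[C@]2(C)[C@H]1C
F9 | step 10 | [(benzyloxy)methyl]diphenylphosphine oxide | O=P(COCc1ccccc1)(c1ccccc1)c1ccccc1
F10 | step 10 | β-hydroxy phosphine oxide adducts of 11 (diastereomers at the two new centres) | O=P(C(OCc1ccccc1)C(O)/C=C(\C)[C@@H](C)[C@H](O[Si](C)(C)C(C)(C)C)CCC#C)(c1ccccc1)c1ccccc1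
F11 | step 17 | C7=C8 trimethylsilyl enol ether of 23 | CC(C)(C)[Si](C)(C)O[C@@H]1CC[C@H]2[C@H](O[Si](C(C)C)(C(C)C)C(C)C)C(O[Si](C)(C)C)=CC[C@]2(C)[C@H]1C
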